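Which set-up ends with the most intermediate, the closed flask or one of the two stirred tanks?

- the set-up with the highest amount of intermediate at the outlet or at the end, in percent of the substrate put in ("none" if the first two lie within 2 percentage points) (noon / dusk / midnight / none)
- amount of intermediate at the outlet or at the end, in percent of the substrate put in, noon
- amount of intermediate at the outlet or at the end, in percent of the substrate put in, dusk
- amount of intermediate at the outlet or at the end, in percent of the substrate put in, midnight

| flask | substrate | remark | time |
|---|---|---|---|
| north-east | 0.016 M | run made earlier |  |
| north-west | 0.0080 M | run made earlier |  |
| east | 0.012 M | run made earlier |  |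
| noon | 0.016 M | a single well-mixed tank run continuously and read at steady state, 2.5 h in it on average |  |
| dusk | 0.016 M | everything together in a closed stirred flask, run for 2.5 h | 2.5 h |
| midnight | 0.016 M | one stirred flow tank at steady state, fed with the mixture as stated, mean residence time 7.50 h |  |

north-east run (percent of the substrate charged)

| time / min | intermediate / % | target / % |
|---|---|---|
| 8.00 | 5 | 1 |
| 15.0 | 12 | 2 |
| 40.0 | 24 | 2 |
| 90.0 | 36 | 11 |

north-west run (percent of the substrate charged)

| time / h | intermediate / % | target / % |
|---|---|---|
| 0.833 | 29 | 7 |
| 1.50 | 37 | 13 |
| 2.50 | 35 | 16 |
| 3.00 | 38 | 14 |

east run (percent of the substrate charged)

| time / h | intermediate / % | target / % |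
|---|---|---|
| 0.250 | 11 | 2 |
| 0.500 | 20 | 3 |
| 1.33 | 33 | 10 |
| 3.00 | 34 | 17 |

(standard deviation of a reading: 1.5 percentage points)

- a species is counted by the substrate in it: one side product counts as two
- the stated concentrations are those of everything mixed, before any reaction; amounts are the same in each set-up
- steps that have been proposed: substrate -> intermediate; intermediate <-> target; intermediate <-> isomer of the product; substrate + target -> side product
- the earlier runs were made in a closed, stirred flask

*What can you say of the substrate, which no column shows?* I count what has left it as intermediate plus target, leaving out the unseen isomer of the product and side product, and north-east at 15.0 min shows 14.0%. Integrating a first-order loss gives [substrate] falling as exp(−kt), so that reading makes k = 0.603 /h. I call this the survival constant, the usual first-order rate constant of substrate loss.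

*One reading, one charge. Isn't that weak?* It is. But north-west, at half the charge, gives 0.536 /h at 0.833 h, a gap I can accept with 1.5 percentage points on each reading.

*And in a tank?* There the balance is algebra, and the surviving share is one over one plus kτ. So I reckon that noon leaves 39.9% of its substrate, while the closed flask at dusk leaves 22.1%, and midnight leaves 18.1%.

*Now the intermediate.* The north-west readings stay nearly level from 1.50 h to 3.00 h, so I take inflow to equal outflow there. With 35% read at 2.50 h, where a first-order loss leaves the same share of substrate as at dusk, I put the net loss constant at 0.381 /h.

*Apply it.* In a tank, intermediate is the converted share divided by one plus that constant times τ, which gives 30.8% at noon and 21.2% at midnight. For dusk I commit to that north-west reading at the same time, 35%, which is more than my figure for either tank. The weak spot is that the net constant rests on one reading.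

The forecast also puts dusk first, with 36% against 28% at noon and 24% at midnight, lower than my noon and higher than my midnight, in its words “Batch wins.”

The flasks give 37.0% at dusk, 26.7% at noon and 20.9% at midnight, so dusk leads, and noon stands 4.1 points below my figure.

    substrate → intermediate (k = 0.590 /h)
    intermediate ⇌ target (K = 0.460, k = 0.750 /h)
    intermediate ⇌ isomer of the product (K = 160, k = 0.310 /h)
    substrate + target → side product (k = 12.0 /M/h)

The 2.5 h of dusk is twice the half-life of substrate by its own step, 1.2 h. For midnight the same constant reckons 0.00290 M, and [substrate] everywhere in that tank stands at 0.00288 M.

The earlier runs and the new flask are calculated with made-up constants; scatter was added.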